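(Readings and results were computed for substances that don't exist; noise was put on by code.)

Time was what I watched in this flask, and I reckoned with what was left, y = c(complex with one exchanged) / c(starting complex charged), and not with what had been made.

all flasks: starting complex 0.057 M
- beta: incoming ligand 1.3 equiv; capture agent 5.7 mM; run made earlier
- delta: incoming ligand 3 equiv; capture agent 5.7 mM; run made earlier
- flask: incoming ligand 2.00 equiv; capture agent 5.70 mM; time 12 min

| run | time / min | complex with one exchanged / % | complex with two exchanged / % |
|---|---|---|---|
| beta | 0.500 | 54 | 10 |
| beta | 1.33 | 43 | 6 |
| beta | 2.50 | 30 | 5 |
| beta | 4.00 | 25 | 6 |
| beta | 6.00 | 20 | 2 |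
| beta | 8.00 | 14 | 3 |
| beta | 10.0 | 15 | 4 |
| delta | 1.33 | 34 | 23 |
| delta | 3.00 | 27 | 20 |
| delta | 4.00 | 20 | 16 |
| delta | 6.00 | 18 | 12 |
| delta | 8.00 | 12 | 9 |
| delta | 10.0 | 11 | 10 |

(readings scatter by 1.5 percentage points)

- percentages count the starting complex that a species holds: one side product counts as two
- reactions considered so far: starting complex + incoming ligand <-> leaving ligand + complex with one exchanged; complex with one exchanged + incoming ligand <-> leaving ligand + complex with two exchanged; starting complex + complex with two exchanged -> side product; complex with one exchanged + capture agent -> trapped intermediate

1. equivalents of incoming ligand to starting complex, everything else as given, that leave most complex with one exchanged at 12 min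
2. the amount of complex with one exchanged then, in percent of the starting complex charged
3. the amount of complex with one exchanged with the amounts as given

1. The first instants: by 0.500 min the beta run already read 54% complex with one exchanged and 10% complex with two exchanged, so I took the ligand exchange to be fast against the spacing of the readings.

2. The middle: in the delta run y fell by 23 percentage points, more than the 10.0% of the starting complex that the capture agent could take one for one, so the reaction of starting complex with complex with two exchanged had to carry the rest.

3. The end: that step joins two complexes whose amounts were falling together, so I expected a second-order loss, in which 1/y rises straight with time. From 1.33 min to 10.0 min, 1/y rose by 0.501 /min in the beta run and 0.709 /min in the delta run.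

4. I took their mean as the drain constant g, the rise of 1/y per minute, 0.605 /min, a reading that carries the scatter of the late points.

5. Starting from the mean of the two readings at 1.33 min, g brought the flask to 11.0% at 12 min. The gap of 0.208 /min between the two rises rested on single late readings of 15% and 11%, each good to 1.5 points, so I read no difference in drain between the two charges from it and left the best charge open.

6. The forecast looked to the high side, with 8 equiv giving 13.5% and 10% as given, holding that “Skewed mixtures survive better”.

The flask held 10.0% at 12 min, and the best charge proved to be 0.486 equiv, giving 14.1%.

    starting complex + incoming ligand ⇌ leaving ligand + complex with one exchanged (K = 5.23, k = 3.97 /M/s)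
    complex with one exchanged + incoming ligand ⇌ leaving ligand + complex with two exchanged (K = 0.450, k = 0.506 /M/s)
    starting complex + complex with two exchanged → side product (k = 1.95 /M/s)
    complex with one exchanged + capture agent → trapped intermediate (k = 0.954 /M/s)

At that best charge, 53.8% of the starting complex still stood. In the flask itself, 1/y rose by 0.693 /min from 6.00 min to 12.0 min, against my g of 0.605 /min. Carrying g on from the flask's 10.0% gave 3.03% for a reading at 50 min, where the same flask held 2.74%.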